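Units are lettered A (outer, joined A2–B2), B (central) and C (outer, joined C2–B4), each numbered as 8-methoxynaphthalen-1-ol.
The retrosynthesis first opens the phenol ring of unit C at C4–C4a and C2–C3. This works because C3 and C4 are plain CH, C2 carries B, and C4a is the only C–H ortho to the carbonyl of a 2-methoxyphenyl ketone; the pieces are an α-aryl 2'-methoxyacetophenone and vinylene carbonate. Next cut is CH2–B4 (ketone α-arylation), then A2–B2 (Negishi coupling).
Forward, naphthalene-1,8-diol gives 8-methoxynaphthalen-1-ol, which is split into a MOM-protected A nucleophile and a 4-bromo-2-iodo B electrophile. Iodide-selective coupling, α-arylation, annulation of unit C's phenol ring and MOM removal follow.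
The B4 bromine is placed on the monomer, para to the free hydroxyl, so no late bromination of a symmetric dimer with uncertain site and statistical outcome is needed.
Stereochemistry: the target has no stereocentre. Assumption: both biaryl axes rotate freely, as the notation defines no axial configuration, so nothing has to be controlled.

Key step: step 8

Step 1
Reactants: 1 naphthalene-1,8-diol
Product: 2 8-methoxynaphthalen-1-ol
Conditions: MeI (1.05 equiv), K2CO3, acetone, reflux, N2
Reagents that add atoms: iodomethane, CI
Why: Williamson etherification stops at the mono-ether because the remaining hydroxyl is tied up in a hydrogen bond to the peri methoxy oxygen and is not deprotonated by carbonate.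

Step 2
Reactants: 2 8-methoxynaphthalen-1-ol
Product: 3 1-methoxy-8-(methoxymethoxy)naphthalene
Conditions: NaH, DMF, 0 °C; MOMCl, 0 °C to rt
Reagents that add atoms: chloromethyl methyl ether, COCCl
Why: Irreversible deprotonation with NaH breaks the peri hydrogen bond and the naphthoxide is alkylated by MOMCl (Williamson-type acetal ether formation).

Step 3
Reactants: 2 8-methoxynaphthalen-1-ol
Product: 4 4-bromo-8-methoxynaphthalen-1-ol
Conditions: NBS (1.0 equiv), MeCN, −20 to 0 °C, dark
Reagents that add atoms: N-bromosuccinimide, O=C1CCC(=O)N1Br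
Why: Electrophilic aromatic bromination goes para to the free hydroxyl, the strongest donor in the molecule, and NBS in acetonitrile favours the para position of 1-naphthols.

Step 4
Reactants: 4 4-bromo-8-methoxynaphthalen-1-ol
Product: 5 4-bromo-2-iodo-8-methoxynaphthalen-1-ol
Conditions: NIS (1.05 equiv), TsOH·H2O (cat.), MeCN, 0 °C to rt
Reagents that add atoms: N-iodosuccinimide, O=C1CCC(=O)N1I
Why: With C4 blocked, electrophilic aromatic iodination can only take the ortho position C2, the last site activated by the hydroxyl.

Step 5
Reactants: 5 4-bromo-2-iodo-8-methoxynaphthalen-1-ol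
Product: 6 4-bromo-2-iodo-8-methoxy-1-(methoxymethoxy)naphthalene
Conditions: NaH, DMF, 0 °C; MOMCl, 0 °C to rt
Reagents that add atoms: chloromethyl methyl ether, COCCl
Why: MOM ether formation via the sodium naphthoxide tolerates both aryl halides, and the small electrophile reaches the hindered oxygen.

Step 6
Reactants: 3 1-methoxy-8-(methoxymethoxy)naphthalene; 6 4-bromo-2-iodo-8-methoxy-1-(methoxymethoxy)naphthalene
Product: 9 4-bromo-8,8'-dimethoxy-1,1'-bis(methoxymethoxy)-2,2'-binaphthalene, via aryllithium 7 (not isolated), via arylzinc chloride 8 (not isolated)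
Conditions: 3 (1.3 equiv), n-BuLi, TMEDA, THF, 0 °C; ZnCl2, 0 °C to rt; then 6, Pd(PPh3)4 (5 mol %), rt to 40 °C
Reagents that add atoms: none
Why: Directed ortho-metalation next to the OMOM group (a stronger director than OMe), transmetalation to zinc and Negishi cross-coupling form A2–B2, and zerovalent palladium inserts into the C–I bond much faster than into C–Br, so the B4 bromide survives.

Step 7
Reactants: 9 4-bromo-8,8'-dimethoxy-1,1'-bis(methoxymethoxy)-2,2'-binaphthalene; 10 2'-methoxyacetophenone
Product: 11 2-[8,8'-dimethoxy-1,1'-bis(methoxymethoxy)-2,2'-binaphthalen-4-yl]-1-(2-methoxyphenyl)ethan-1-one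
Conditions: 10 (1.3 equiv), Pd2(dba)3 (2.5 mol %), [HP(t-Bu)3]BF4 (6 mol %), NaOt-Bu (2.2 equiv), THF, 60 °C
Reagents that add atoms: none
Why: Palladium-catalysed ketone α-arylation (Buchwald–Hartwig type) with a bulky electron-rich phosphine couples the sodium enolate with the naphthyl bromide, and the hindered, more acidic product rests as its enolate, which prevents a second arylation.

Step 8
Reactants: 11 2-[8,8'-dimethoxy-1,1'-bis(methoxymethoxy)-2,2'-binaphthalen-4-yl]-1-(2-methoxyphenyl)ethan-1-one; 12 vinylene carbonate
Product: 14 8-methoxy-2-[8,8'-dimethoxy-1,1'-bis(methoxymethoxy)-2,2'-binaphthalen-4-yl]naphthalen-1-ol, via keto aldehyde 13 (not isolated)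
Conditions: 12 (3 equiv), [Cp*RhCl2]2 (5 mol %), AgSbF6 (20 mol %), NaOAc (50 mol %), DCE, 80 °C
Reagents that add atoms: none
Why: Proposed new method: the cationic Cp*Rh species (trivalent rhodium) formed from [Cp*RhCl2]2 and AgSbF6 binds the ketone oxygen of 11 and cleaves the single ortho C–H of the methoxyphenyl ring by acetate-assisted concerted metalation–deprotonation to a five-membered rhodacycle, vinylene carbonate inserts into the Rh–C bond (new bond C4–C4a of unit C), and β-oxygen elimination with loss of CO2 leaves the 2-oxoethyl group of 13 while rhodium stays trivalent, so no oxidant is needed. The CH2 of 13, acidified by the ketone and by ring B, then adds as its enol or enolate to the aldehyde (new bond C2–C3), water is lost and the ring aromatises to the naphthol. The closest known reaction types are the trivalent-rhodium [4+2] annulations of α-activated aryl ketones with alkynes to 1-naphthols and the vinylene carbonate annulations of benzamides to 3,4-unsubstituted isoquinolones; a plain α-aryl ketone with vinylene carbonate is the untested combination. The one new ring, the phenol ring of unit C, closes by a 6-(enolendo)-exo-trig aldol condensation driven by aromatisation, and no stereocentre is formed. The step needs site selectivity for the methoxyphenyl ortho C–H, which the substrate secures: only there is a five-membered chelate possible, the other ortho position carries OMe, B3–H is flanked by two substituents and B5–H would need a seven-membered metallacycle. The C8 methoxy group also blocks the peri position of the new naphthol, so the free hydroxyl cannot direct a second annulation.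

Step 9
Reactants: 14 8-methoxy-2-[8,8'-dimethoxy-1,1'-bis(methoxymethoxy)-2,2'-binaphthalen-4-yl]naphthalen-1-ol
Product: 15 8,8',8''-trimethoxy-[2,2':4',2''-ternaphthalene]-1,1',1''-triol (CNP0482979.0)
Conditions: HCl (3 M aq.), MeOH–THF, 45 °C, argon
Reagents that add atoms: none
Why: Acid-catalysed acetal cleavage removes both MOM groups as dimethoxymethane in methanol, while the aryl methyl ethers are inert to dilute acid.

Compound list
1 | naphthalene-1,8-diol | Oc1cccc2cccc(O)c12 | starting material
2 | 8-methoxynaphthalen-1-ol | COc1cccc2cccc(O)c12 | intermediate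
3 | 1-methoxy-8-(methoxymethoxy)naphthalene | COCOc1cccc2cccc(OC)c12 | intermediate
4 | 4-bromo-8-methoxynaphthalen-1-ol | COc1cccc2c(Br)ccc(O)c12 | intermediate
5 | 4-bromo-2-iodo-8-methoxynaphthalen-1-ol | COc1cccc2c(Br)cc(I)c(O)c12 | intermediate
6 | 4-bromo-2-iodo-8-methoxy-1-(methoxymethoxy)naphthalene | COCOc1c(I)cc(Br)c2cccc(OC)c12 | intermediate
7 | [8-methoxy-1-(methoxymethoxy)naphthalen-2-yl]lithium | [Li]c1ccc2cccc(OC)c2c1OCOC | intermediate
8 | chloro[8-methoxy-1-(methoxymethoxy)naphthalen-2-yl]zinc | Cl[Zn]c1ccc2cccc(OC)c2c1OCOC | intermediate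
9 | 4-bromo-8,8'-dimethoxy-1,1'-bis(methoxymethoxy)-2,2'-binaphthalene | COCOc1c(-c2ccc3cccc(OC)c3c2OCOC)cc(Br)c2cccc(OC)c12 | intermediate
10 | 2'-methoxyacetophenone | COc1ccccc1C(C)=O | starting material
11 | 2-[8,8'-dimethoxy-1,1'-bis(methoxymethoxy)-2,2'-binaphthalen-4-yl]-1-(2-methoxyphenyl)ethan-1-one | COc1ccccc1C(=O)Cc1cc(-c2ccc3cccc(OC)c3c2OCOC)c(OCOC)c2c(OC)cccc12 | intermediate
12 | vinylene carbonate (1,3-dioxol-2-one) | O=C1OC=CO1 | starting material
13 | 2-{2-[2-(8,8'-dimethoxy-1,1'-bis(methoxymethoxy)-2,2'-binaphthalen-4-yl)acetyl]-3-methoxyphenyl}acetaldehyde | COc1cccc(CC=O)c1C(=O)Cc1cc(-c2ccc3cccc(OC)c3c2OCOC)c(OCOC)c2c(OC)cccc12 | intermediate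
14 | 8-methoxy-2-[8,8'-dimethoxy-1,1'-bis(methoxymethoxy)-2,2'-binaphthalen-4-yl]naphthalen-1-ol | COc1cccc2ccc(-c3cc(-c4ccc5cccc(OC)c5c4OCOC)c(OCOC)c4c(OC)cccc34)c(O)c12 | intermediate
15 | 8,8',8''-trimethoxy-[2,2':4',2''-ternaphthalene]-1,1',1''-triol | COc1cccc2ccc(-c3cc(-c4ccc5cccc(OC)c5c4O)c4cccc(OC)c4c3O)c(O)c12 | target

Total step count: 9. Longest linear sequence: 8 steps (steps 1, 3, 4, 5, 6, 7, 8, 9).

Steps most likely to fail

Step 8. The ketone may bind rhodium too weakly for C–H cleavage, the aldol closure may stall after the insertion, or the MOM acetals may be lost in the Lewis-acidic medium. The fallback gives up the annulation and forms B4–C2 by cross-coupling. It sets out from bromide 9, which is coupled with arylzinc chloride 8 (made from 3 as in step 6) using Pd2(dba)3 and SPhos in THF at 60 °C. This Negishi coupling should give 8,8',8''-trimethoxy-1,1',1''-tris(methoxymethoxy)-2,2':4',2''-ternaphthalene F1. Treatment of F1 with HCl in MeOH–THF, as in step 9, removes all three MOM groups, and the route is rejoined at target 15.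

Step 7. Oxidative addition at the peri-hindered B4 bromide may be slow, so that reduction of the C–Br bond or self-condensation of the ketone enolate takes over. The fallback builds the side chain stepwise from bromide 9. Stille coupling with allyltributylstannane (Pd(PPh3)4, toluene, 100 °C) should give 4-allyl-8,8'-dimethoxy-1,1'-bis(methoxymethoxy)-2,2'-binaphthalene F2. Lemieux–Johnson cleavage (OsO4 cat., NaIO4, 2,6-lutidine, dioxane–water) should then give 2-[8,8'-dimethoxy-1,1'-bis(methoxymethoxy)-2,2'-binaphthalen-4-yl]acetaldehyde F3. Addition of 2-methoxyphenylmagnesium bromide in THF at −78 °C should give racemic 2-[8,8'-dimethoxy-1,1'-bis(methoxymethoxy)-2,2'-binaphthalen-4-yl]-1-(2-methoxyphenyl)ethan-1-ol F4. Dess–Martin oxidation of F4 returns to the route at ketone 11.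

Step 6. Metalation of 3 may be incomplete or may occur next to the methoxy group instead of the OMOM group, which would give a regioisomeric biaryl. The fallback fixes the metal position with a halogen and sets out from naphthol 2. Amine-mediated ortho-bromination (NBS, i-Pr2NH cat., CH2Cl2, 0 °C) should give 2-bromo-8-methoxynaphthalen-1-ol F5. MOM protection (NaH, MOMCl, DMF) should give 2-bromo-8-methoxy-1-(methoxymethoxy)naphthalene F6. Bromine–lithium exchange of F6 with n-BuLi in THF at −78 °C gives aryllithium 7 at a defined position, where the route is rejoined and continues through 8 to 9 as in step 6.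

Further compounds
F1 | step 8 | 8,8',8''-trimethoxy-1,1',1''-tris(methoxymethoxy)-2,2':4',2''-ternaphthalene | COCOc1c(-c2cc(-c3ccc4cccc(OC)c4c3OCOC)c(OCOC)c3c(OC)cccc23)ccc2cccc(OC)c12
F2 | step 7 | 4-allyl-8,8'-dimethoxy-1,1'-bis(methoxymethoxy)-2,2'-binaphthalene | C=CCc1cc(-c2ccc3cccc(OC)c3c2OCOC)c(OCOC)c2c(OC)cccc12
F3 | step 7 | 2-[8,8'-dimethoxy-1,1'-bis(methoxymethoxy)-2,2'-binaphthalen-4-yl]acetaldehyde | O=CCc1cc(-c2ccc3cccc(OC)c3c2OCOC)c(OCOC)c2c(OC)cccc12
F4 | step 7 | 2-[8,8'-dimethoxy-1,1'-bis(methoxymethoxy)-2,2'-binaphthalen-4-yl]-1-(2-methoxyphenyl)ethan-1-ol (racemic) | COc1ccccc1C(O)Cc1cc(-c2ccc3cccc(OC)c3c2OCOC)c(OCOC)c2c(OC)cccc12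
F5 | step 6 | 2-bromo-8-methoxynaphthalen-1-ol | COc1cccc2ccc(Br)c(O)c12
F6 | step 6 | 2-bromo-8-methoxy-1-(methoxymethoxy)naphthalene | COCOc1c(Br)ccc2cccc(OC)c12
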